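**Plan**

1. Numbering: oxolane ring A = O1, C2 (aryl), C3 (carries C9H2–O–acyl), C4 (carries benzylic C7′H2), C5 (OCH2). Retrosynthetic cuts, in order: the ester C9O–CO and the two benzyl ethers; the aryl–C7′ bond; the ring bond C4–C5; the ether O1–C5 and the ring-B alkene; the C2–C3 bond.
2. Forward: anti-selective (hydroxymethyl)allylation of O-benzylvanillin gives the C2/C3 diol; an acrylate on O(C9) and metathesis close a temporary δ-lactone (ring B: C3, C9, O, C=O, C7′, C4); O1 receives a CH2CO2H arm; a decarboxylative radical cyclisation closes ring A; ring B is opened and its carboxyl is exchanged for the aryl group; esterification and debenzylation finish.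
3. Enabling feature: O1 is an ether oxygen next to the CH2 group C5, so C5 can be generated as an α-oxy radical from O1–CH2–CO2H. C9–O and C7′ are 1,4-related through C3–C4, so they can be tied into ring B, which makes C4=C7′ an electron-poor ring alkene facing that radical.
4. Stereochemistry: C2 and C3 come from the catalyst-controlled anti allylation; C4 comes from the forced cis fusion of rings A and B in the key step; the side-chain centre is bought as (2R)-2-methylbutanoic acid.
5. Helpers and their removal: the CO2H on C5 leaves as CO2 in the key step; the lactone carbonyl of ring B leaves as CO2 when the aryl group is placed on C7′.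

Key step: step 6

Remark: the SEGPHOS antipode in step 1 is taken to be the one that leads to the (1R,2S)-diol; the atom labels O1, C2–C5, C7′ and C9 in the Why lines are those of the plan.

Step 1
Reactants: 1 4-(benzyloxy)-3-methoxybenzaldehyde; 2 4-ethenyl-1,3-dioxolan-2-one (racemic)
Product: 3 (1R,2S)-1-[4-(benzyloxy)-3-methoxyphenyl]-2-ethenylpropane-1,3-diol
Conditions: [Ir(cod)Cl]2 (2.5 mol%), SEGPHOS (5 mol%, antipode as in the remark), 4-cyano-3-nitrobenzoic acid (10 mol%), K3PO4 (cat.), i-PrOH (2 equiv), THF, 60 °C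
Reagents that add atoms: none
Why: Iridium-catalysed transfer-hydrogenative carbonyl (hydroxymethyl)allylation (Krische-type allylation): decarboxylative ionisation of 2 gives a hydroxymethyl-substituted allyl iridium species whose (E)-σ-allyl form adds to the aldehyde through a closed chair transition state, which sets the anti relation between C2–OH and C3–CH2OH, while the chiral bisphosphine on the cyclometallated iridium centre sets the absolute configuration (1R,2S).

Step 2
Reactants: 3 (1R,2S)-1-[4-(benzyloxy)-3-methoxyphenyl]-2-ethenylpropane-1,3-diol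
Product: 4 (2S)-2-{(R)-[4-(benzyloxy)-3-methoxyphenyl](hydroxy)methyl}but-3-en-1-yl prop-2-enoate
Conditions: acryloyl chloride (1.05 equiv), Et3N, CH2Cl2, −78 °C
Reagents that add atoms: acryloyl chloride, C=CC(Cl)=O
Why: Kinetically selective O-acylation: at −78 °C the acid chloride esterifies the unhindered primary hydroxyl in preference to the hindered secondary benzylic one, and no stereocentre is involved.

Step 3
Reactants: 4 (2S)-2-{(R)-[4-(benzyloxy)-3-methoxyphenyl](hydroxy)methyl}but-3-en-1-yl prop-2-enoate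
Product: 5 (5S)-5-{(R)-[4-(benzyloxy)-3-methoxyphenyl](hydroxy)methyl}-5,6-dihydro-2H-pyran-2-one
Conditions: second-generation Grubbs catalyst (5 mol%), CH2Cl2 (high dilution), 40 °C
Reagents that add atoms: none
Why: Ring-closing olefin metathesis of the acrylate onto the vinyl group forms the six-membered α,β-unsaturated lactone (ring B) with loss of ethene, the ring enforcing the Z alkene and the free secondary alcohol being tolerated by the ruthenium carbene.

Step 4
Reactants: 5 (5S)-5-{(R)-[4-(benzyloxy)-3-methoxyphenyl](hydroxy)methyl}-5,6-dihydro-2H-pyran-2-one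
Product: 6 ethyl 2-{(R)-[4-(benzyloxy)-3-methoxyphenyl][(3S)-6-oxo-3,6-dihydro-2H-pyran-3-yl]methoxy}acetate
Conditions: ethyl diazoacetate (slow addition), Rh2(OAc)4 (1 mol%), CH2Cl2, 25 °C
Reagents that add atoms: ethyl diazoacetate, CCOC(=O)C=[N+]=[N-]
Why: Dirhodium-carbenoid O–H insertion forms the O1–C5 ether under neutral conditions, so that the base-sensitive lactone and the C3 stereocentre are not exposed to alkoxide, the C2–O bond is not broken (retention at C2), and the electron-poor ring alkene is not cyclopropanated.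

Step 5
Reactants: 6 ethyl 2-{(R)-[4-(benzyloxy)-3-methoxyphenyl][(3S)-6-oxo-3,6-dihydro-2H-pyran-3-yl]methoxy}acetate
Product: 8 2-{(R)-[4-(benzyloxy)-3-methoxyphenyl][(3S)-6-oxo-3,6-dihydro-2H-pyran-3-yl]methoxy}acetic acid, via dilithium ring-opened dicarboxylate 7 (not isolated)
Conditions: LiOH (2.5 equiv), THF/H2O, 0 °C; then 1 M HCl to pH 3, 25 °C
Reagents that add atoms: lithium hydroxide, [Li+].[OH-]
Why: Ester saponification: hydroxide cleaves the activated alkoxyacetate and also opens ring B to the (Z)-hydroxy enoate 7, which on acidification should reclose spontaneously to the six-membered lactone (lactonisation of a (Z)-5-hydroxy-2-enoic acid) while the alkoxyacetic acid stays free; the cold, short contact is chosen to avoid deprotonation at C3.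

Step 6
Reactants: 8 2-{(R)-[4-(benzyloxy)-3-methoxyphenyl][(3S)-6-oxo-3,6-dihydro-2H-pyran-3-yl]methoxy}acetic acid
Product: 9 (3R,3aS,7aS)-3-[4-(benzyloxy)-3-methoxyphenyl]hexahydro-6H-furo[3,4-c]pyran-6-one (cis-fused oxolane/δ-lactone)
Conditions: Ir[dF(CF3)ppy]2(dtbbpy)PF6 (1 mol%), K2HPO4 (1.2 equiv), DMF (0.02 M, degassed), blue LEDs (450 nm), 25 °C
Reagents that add atoms: none
Why: Visible-light excitation gives an excited trivalent iridium oxidant that takes one electron from the carboxylate of 8; loss of CO2 leaves the nucleophilic α-oxy radical O1–C5H2•, which adds to the β-carbon C4 of the unsaturated δ-lactone, and the α-acyl radical at C7′ is reduced by divalent iridium to the lactone enolate and protonated (redox-neutral decarboxylative Giese reaction; the closest known type is the photoredox decarboxylative conjugate addition of α-alkoxy acids to enoates). Ring A (O1–C2–C3–C4–C5) closes in the 5-exo-trig mode on the C4=C7′ bond, which lies inside ring B. The new stereocentre C4 is controlled by the ring fusion: the three-atom tether C2–O1–C5 hangs from C3 and can reach C4 only on the face of ring B that carries it, so rings A and B must fuse cis, which places C7′ cis to C9 on ring A (C4 = S). The pre-set anti relation C2/C3 puts the aryl group on the convex face of the forming bicycle, so nothing opposes this approach. The step needs regioselectivity (C4 over C7′), secured by ring size and by the polarity match of the electron-rich radical with the enoate β-carbon, and chemoselective oxidation of the carboxylate beside two dialkoxyarene rings, secured by the low oxidation potential of an α-alkoxy carboxylate.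

Step 7
Reactants: 9 (3R,3aS,7aS)-3-[4-(benzyloxy)-3-methoxyphenyl]hexahydro-6H-furo[3,4-c]pyran-6-one; 10 1-(benzyloxy)-4-bromo-2-methoxybenzene
Product: 12 [(2R,3S,4S)-2-[4-(benzyloxy)-3-methoxyphenyl]-4-{[4-(benzyloxy)-3-methoxyphenyl]methyl}oxolan-3-yl]methanol, via caesium hydroxy carboxylate 11 (not isolated)
Conditions: CsOH·H2O (1.0 equiv), THF/H2O, 25 °C, evaporate; then 10 (1.5 equiv), NiCl2(dme) (10 mol%), 4,4′-di-tert-butyl-2,2′-bipyridine (15 mol%), Ir[dF(CF3)ppy]2(dtbbpy)PF6 (2 mol%), phthalimide (additive), DMSO, blue LEDs, 25 °C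
Reagents that add atoms: none
Why: Lactone hydrolysis followed by metallaphotoredox decarboxylative arylation: hydroxide opens ring B to the caesium δ-hydroxy carboxylate, which cannot relactonise without acid, photo-oxidation and loss of CO2 give the primary radical at C7′, and this is captured by the aryl nickel species formed by oxidative addition of zerovalent nickel to 10, reductive elimination making the C7′–aryl bond; C3 and C4 are untouched, so the cis relation is kept.

Step 8
Reactants: 12 [(2R,3S,4S)-2-[4-(benzyloxy)-3-methoxyphenyl]-4-{[4-(benzyloxy)-3-methoxyphenyl]methyl}oxolan-3-yl]methanol; 13 (2R)-2-methylbutanoic acid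
Product: 14 [(2R,3S,4S)-2-[4-(benzyloxy)-3-methoxyphenyl]-4-{[4-(benzyloxy)-3-methoxyphenyl]methyl}oxolan-3-yl]methyl (2R)-2-methylbutanoate
Conditions: N,N′-dicyclohexylcarbodiimide (1.2 equiv), DMAP (0.1 equiv), CH2Cl2, 0 to 25 °C
Reagents that add atoms: none
Why: Steglich esterification: the only free hydroxyl is acylated through the O-acylisourea and acylpyridinium species, a mode of activation that avoids ketene formation and therefore keeps the α-stereocentre of 13.

Step 9
Reactants: 14 [(2R,3S,4S)-2-[4-(benzyloxy)-3-methoxyphenyl]-4-{[4-(benzyloxy)-3-methoxyphenyl]methyl}oxolan-3-yl]methyl (2R)-2-methylbutanoate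
Product: 15 [(2R,3S,4S)-2-(4-hydroxy-3-methoxyphenyl)-4-[(4-hydroxy-3-methoxyphenyl)methyl]oxolan-3-yl]methyl (2R)-2-methylbutanoate (CNP0315069.1)
Conditions: H2 (1 atm), 10% Pd/C, EtOAc, 25 °C, stopped at complete debenzylation
Reagents that add atoms: none
Why: Catalytic hydrogenolysis cleaves the two aryl benzyl ethers faster than the benzylic C2–O1 bond of ring A, which together with neutral solvent, ambient pressure and timely interruption should leave the oxolane, the ester and all four stereocentres intact.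

**Compound list**

1 | 4-(benzyloxy)-3-methoxybenzaldehyde | O=Cc1ccc(OCc2ccccc2)c(OC)c1 | starting material
2 | 4-ethenyl-1,3-dioxolan-2-one (racemic vinyl ethylene carbonate) | C=CC1COC(=O)O1 | starting material
3 | (1R,2S)-1-[4-(benzyloxy)-3-methoxyphenyl]-2-ethenylpropane-1,3-diol | OC[C@@H]([C@@H](O)c1ccc(OCc2ccccc2)c(OC)c1)C=C | intermediate
4 | (2S)-2-{(R)-[4-(benzyloxy)-3-methoxyphenyl](hydroxy)methyl}but-3-en-1-yl prop-2-enoate | C=CC(=O)OC[C@@H]([C@@H](O)c1ccc(OCc2ccccc2)c(OC)c1)C=C | intermediate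
5 | (5S)-5-{(R)-[4-(benzyloxy)-3-methoxyphenyl](hydroxy)methyl}-5,6-dihydro-2H-pyran-2-one | O=C1OC[C@@H]([C@@H](O)c2ccc(OCc3ccccc3)c(OC)c2)C=C1 | intermediate
6 | ethyl 2-{(R)-[4-(benzyloxy)-3-methoxyphenyl][(3S)-6-oxo-3,6-dihydro-2H-pyran-3-yl]methoxy}acetate | CCOC(=O)CO[C@H]([C@@H]1COC(=O)C=C1)c1ccc(OCc2ccccc2)c(OC)c1 | intermediate
7 | dilithium (2Z,4S,5R)-5-[4-(benzyloxy)-3-methoxyphenyl]-5-(carboxylatomethoxy)-4-(hydroxymethyl)pent-2-enoate | [Li+].[Li+].[O-]C(=O)/C=C\[C@@H](CO)[C@@H](OCC([O-])=O)c1ccc(OCc2ccccc2)c(OC)c1 | intermediate (not isolated)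
8 | 2-{(R)-[4-(benzyloxy)-3-methoxyphenyl][(3S)-6-oxo-3,6-dihydro-2H-pyran-3-yl]methoxy}acetic acid | OC(=O)CO[C@H]([C@@H]1COC(=O)C=C1)c1ccc(OCc2ccccc2)c(OC)c1 | intermediate
9 | (3R,3aS,7aS)-3-[4-(benzyloxy)-3-methoxyphenyl]hexahydro-6H-furo[3,4-c]pyran-6-one | O=C1OC[C@@H]2[C@H](C1)CO[C@H]2c1ccc(OCc3ccccc3)c(OC)c1 | intermediate
10 | 1-(benzyloxy)-4-bromo-2-methoxybenzene | Brc1ccc(OCc2ccccc2)c(OC)c1 | starting material
11 | caesium 2-[(3S,4S,5R)-5-[4-(benzyloxy)-3-methoxyphenyl]-4-(hydroxymethyl)oxolan-3-yl]acetate | [Cs+].OC[C@@H]1[C@H](CC([O-])=O)CO[C@H]1c1ccc(OCc2ccccc2)c(OC)c1 | intermediate (not isolated)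
12 | [(2R,3S,4S)-2-[4-(benzyloxy)-3-methoxyphenyl]-4-{[4-(benzyloxy)-3-methoxyphenyl]methyl}oxolan-3-yl]methanol | OC[C@@H]1[C@H](Cc2ccc(OCc3ccccc3)c(OC)c2)CO[C@H]1c1ccc(OCc2ccccc2)c(OC)c1 | intermediate
13 | (2R)-2-methylbutanoic acid | CC[C@@H](C)C(=O)O | starting material
14 | [(2R,3S,4S)-2-[4-(benzyloxy)-3-methoxyphenyl]-4-{[4-(benzyloxy)-3-methoxyphenyl]methyl}oxolan-3-yl]methyl (2R)-2-methylbutanoate | CC[C@@H](C)C(=O)OC[C@@H]1[C@H](Cc2ccc(OCc3ccccc3)c(OC)c2)CO[C@H]1c1ccc(OCc2ccccc2)c(OC)c1 | intermediate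
15 | [(2R,3S,4S)-2-(4-hydroxy-3-methoxyphenyl)-4-[(4-hydroxy-3-methoxyphenyl)methyl]oxolan-3-yl]methyl (2R)-2-methylbutanoate | CC[C@@H](C)C(=O)OC[C@@H]1[C@H](Cc2ccc(O)c(OC)c2)CO[C@H]1c1ccc(O)c(OC)c1 | target

**Step count and risks**

Total steps: 9. Longest linear sequence: 9 steps (1 to 15).

Steps most likely to fail, with fallbacks:

1. Step 7. The unstabilised primary carboxylate may be oxidised too slowly, so that electron transfer from the dialkoxyarene rings, O-arylation of the carboxylate or simple protodecarboxylation outruns capture of the C7′ radical at nickel.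
The fallback sets out from lactone 9 and comes back at alcohol 12; it generates the radical reductively from a redox-active ester instead.
Lactone 9 is opened with CsOH to salt 11, and treatment with tert-butyldimethylsilyl chloride and imidazole in DMF should give the bis-silylated compound tert-butyldimethylsilyl 2-[(3S,4S,5R)-5-[4-(benzyloxy)-3-methoxyphenyl]-4-{[(tert-butyldimethylsilyl)oxy]methyl}oxolan-3-yl]acetate F1 (not isolated). Its silyl ester is cleaved with K2CO3 in THF/H2O to 2-[(3S,4S,5R)-5-[4-(benzyloxy)-3-methoxyphenyl]-4-{[(tert-butyldimethylsilyl)oxy]methyl}oxolan-3-yl]acetic acid F2.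
N-Hydroxyphthalimide, N,N′-diisopropylcarbodiimide and DMAP convert this into 1,3-dioxoisoindolin-2-yl 2-[(3S,4S,5R)-5-[4-(benzyloxy)-3-methoxyphenyl]-4-{[(tert-butyldimethylsilyl)oxy]methyl}oxolan-3-yl]acetate F3.
Bromide 10 is turned by bromine–lithium exchange (n-BuLi, THF, −78 °C) and ZnCl2 into [4-(benzyloxy)-3-methoxyphenyl]zinc chloride F4.
A nickel-catalysed decarboxylative Negishi coupling of the two (NiCl2(dme), 4,4′-di-tert-butyl-2,2′-bipyridine, THF/DMF, 25 °C) should give tert-butyl{[(2R,3S,4S)-2-[4-(benzyloxy)-3-methoxyphenyl]-4-{[4-(benzyloxy)-3-methoxyphenyl]methyl}oxolan-3-yl]methoxy}dimethylsilane F5, and Bu4NF in THF returns 12.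

2. Step 6. Oxidative generation of the radical may be inefficient, or may be accompanied by electron transfer from the electron-rich benzylic ether and its fragmentation, so that the α-oxy radical is formed too slowly to cyclise cleanly.
The fallback sets out from acid 8 and comes back at lactone 9; it replaces the oxidative carboxylate activation by reductive fragmentation of a redox-active ester, so that no oxidant is present.
Acid 8 is condensed with N-hydroxyphthalimide (N,N′-diisopropylcarbodiimide, DMAP cat., CH2Cl2) to 1,3-dioxoisoindolin-2-yl 2-{(R)-[4-(benzyloxy)-3-methoxyphenyl][(3S)-6-oxo-3,6-dihydro-2H-pyran-3-yl]methoxy}acetate F6. Irradiation with blue light in the presence of Ru(bpy)3Cl2, Hantzsch ester and i-Pr2NEt (CH2Cl2, 25 °C) should release the same O1–C5H2• radical by single-electron reduction. This radical cyclises as in step 6, and the α-acyl radical is quenched by hydrogen transfer from the Hantzsch ester to give 9.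

3. Step 5. Hydroxide may deprotonate the γ-position C3 of the unsaturated lactone (epimerisation) or add in conjugate fashion, and the ring-opened hydroxy enoate may not reclose cleanly on acidification.
The fallback sets out from diol 3 and comes back at acid 8; it places the carboxymethyl group by Williamson etherification before any base-sensitive ester exists, so that no ester has to be hydrolysed.
Diol 3 is silylated at the primary hydroxyl (triisopropylsilyl chloride, imidazole, DMF) to (1R,2S)-1-[4-(benzyloxy)-3-methoxyphenyl]-2-({[tri(propan-2-yl)silyl]oxy}methyl)but-3-en-1-ol F7.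
NaH and bromoacetic acid in THF (0 to 25 °C, acidic work-up) should give 2-{[(1R,2S)-1-[4-(benzyloxy)-3-methoxyphenyl]-2-({[tri(propan-2-yl)silyl]oxy}methyl)but-3-en-1-yl]oxy}acetic acid F8.
Bu4NF in THF frees 2-{[(1R,2S)-1-[4-(benzyloxy)-3-methoxyphenyl]-2-(hydroxymethyl)but-3-en-1-yl]oxy}acetic acid F9.
Acryloyl chloride (2.2 equiv) and Et3N at −78 °C acylate the hydroxyl and the carboxyl group to the mixed anhydride 2-{[(1R,2S)-1-[4-(benzyloxy)-3-methoxyphenyl]-2-[(prop-2-enoyloxy)methyl]but-3-en-1-yl]oxy}acetic prop-2-enoic anhydride F10 (not isolated). Aqueous NaHCO3 work-up hydrolyses this to 2-{[(1R,2S)-1-[4-(benzyloxy)-3-methoxyphenyl]-2-[(prop-2-enoyloxy)methyl]but-3-en-1-yl]oxy}acetic acid F11.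
Ring-closing metathesis with the second-generation Grubbs catalyst (CH2Cl2, 40 °C) then gives 8.

**Further compounds**

F1 | step 7 | tert-butyldimethylsilyl 2-[(3S,4S,5R)-5-[4-(benzyloxy)-3-methoxyphenyl]-4-{[(tert-butyldimethylsilyl)oxy]methyl}oxolan-3-yl]acetate | CC(C)(C)[Si](C)(C)OC[C@@H]1[C@H](CC(=O)O[Si](C)(C)C(C)(C)C)CO[C@H]1c1ccc(OCc2ccccc2)c(OC)c1
F2 | step 7 | 2-[(3S,4S,5R)-5-[4-(benzyloxy)-3-methoxyphenyl]-4-{[(tert-butyldimethylsilyl)oxy]methyl}oxolan-3-yl]acetic acid | CC(C)(C)[Si](C)(C)OC[C@@H]1[C@H](CC(O)=O)CO[C@H]1c1ccc(OCc2ccccc2)c(OC)c1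
F3 | step 7 | 1,3-dioxoisoindolin-2-yl 2-[(3S,4S,5R)-5-[4-(benzyloxy)-3-methoxyphenyl]-4-{[(tert-butyldimethylsilyl)oxy]methyl}oxolan-3-yl]acetate | CC(C)(C)[Si](C)(C)OC[C@@H]1[C@H](CC(=O)ON2C(=O)c3ccccc3C2=O)CO[C@H]1c1ccc(OCc2ccccc2)c(OC)c1
F4 | step 7 | [4-(benzyloxy)-3-methoxyphenyl]zinc chloride | Cl[Zn]c1ccc(OCc2ccccc2)c(OC)c1
F5 | step 7 | tert-butyl{[(2R,3S,4S)-2-[4-(benzyloxy)-3-methoxyphenyl]-4-{[4-(benzyloxy)-3-methoxyphenyl]methyl}oxolan-3-yl]methoxy}dimethylsilane | CC(C)(C)[Si](C)(C)OC[C@@H]1[C@H](Cc2ccc(OCc3ccccc3)c(OC)c2)CO[C@H]1c1ccc(OCc2ccccc2)c(OC)c1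
F6 | step 6 | 1,3-dioxoisoindolin-2-yl 2-{(R)-[4-(benzyloxy)-3-methoxyphenyl][(3S)-6-oxo-3,6-dihydro-2H-pyran-3-yl]methoxy}acetate | O=C(CO[C@H]([C@@H]1COC(=O)C=C1)c1ccc(OCc2ccccc2)c(OC)c1)ON1C(=O)c2ccccc2C1=O
F7 | step 5 | (1R,2S)-1-[4-(benzyloxy)-3-methoxyphenyl]-2-({[tri(propan-2-yl)silyl]oxy}methyl)but-3-en-1-ol | CC(C)[Si](OC[C@@H]([C@@H](O)c1ccc(OCc2ccccc2)c(OC)c1)C=C)(C(C)C)C(C)C
F8 | step 5 | 2-{[(1R,2S)-1-[4-(benzyloxy)-3-methoxyphenyl]-2-({[tri(propan-2-yl)silyl]oxy}methyl)but-3-en-1-yl]oxy}acetic acid | CC(C)[Si](OC[C@@H]([C@@H](OCC(O)=O)c1ccc(OCc2ccccc2)c(OC)c1)C=C)(C(C)C)C(C)C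
F9 | step 5 | 2-{[(1R,2S)-1-[4-(benzyloxy)-3-methoxyphenyl]-2-(hydroxymethyl)but-3-en-1-yl]oxy}acetic acid | OC[C@@H]([C@@H](OCC(O)=O)c1ccc(OCc2ccccc2)c(OC)c1)C=C
F10 | step 5 | 2-{[(1R,2S)-1-[4-(benzyloxy)-3-methoxyphenyl]-2-[(prop-2-enoyloxy)methyl]but-3-en-1-yl]oxy}acetic prop-2-enoic anhydride | C=CC(=O)OC[C@@H]([C@@H](OCC(=O)OC(=O)C=C)c1ccc(OCc2ccccc2)c(OC)c1)C=C
F11 | step 5 | 2-{[(1R,2S)-1-[4-(benzyloxy)-3-methoxyphenyl]-2-[(prop-2-enoyloxy)methyl]but-3-en-1-yl]oxy}acetic acid | C=CC(=O)OC[C@@H]([C@@H](OCC(O)=O)c1ccc(OCc2ccccc2)c(OC)c1)C=C
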